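I nearly integrated feed profiles and cold holds before asking what one molecule of starting material could become. It had a fork: protic impurity turned it into quenched substrate, and reagent turned it into target.

the same everywhere: protic impurity 1.05 mM
- east: starting material 21 mM; reagent 25.2 mM; temperature 10 °C; run made earlier
- south: starting material 29 mM; reagent 25.2 mM; temperature 25 °C; run made earlier
- north-west: starting material 46 mM; reagent 25.2 mM; temperature 10 °C; run made earlier
- cedar: starting material 21 mM; reagent 25.2 mM; everything together at the start at −5 °C, warmed to 25 °C at 10 h; time 50 h
- oak: starting material 21 mM; reagent 25.2 mM (fed, over 10 h); temperature 25 °C; all else is in the flask from the start; the feed brings no volume worth counting; time 50 h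
- elm: starting material 21 mM (fed, over 10 h); reagent 25.2 mM; temperature 25 °C; all else is in the flask from the start; the feed brings no volume worth counting; time 50 h
- alder: starting material 21 mM; reagent 25.2 mM; temperature 25 °C; everything together at the start; time 50 h
- ash: starting material 21 mM; reagent 25.2 mM (fed, over 10 h); the addition at −5 °C, then warmed to 25 °C; the feed brings no volume worth counting; time 50 h

| run | time / h | target / % | starting material / % |
|---|---|---|---|
| east | 8.00 | 0.6 | 95.0 |
| east | 15.0 | 1.6 | 93.8 |
| east | 30.0 | 10.1 | 85.0 |
| east | 48.0 | 61.1 | 33.8 |
| east | 96.0 | 91.6 | 1.7 |
| south | 3.00 | 0 | 95.8 |
| south | 6.00 | 5.3 | 90.8 |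
| south | 12.0 | 58.2 | 37.5 |
| south | 20.0 | 80.4 | 16.9 |
| south | 40.0 | 84.9 | 10.9 |
| north-west | 6.00 | 0.2 | 97.7 |
| north-west | 12.0 | 2.2 | 95.2 |
| north-west | 25.0 | 47.0 | 51.7 |
| north-west | 40.0 | 53.7 | 42.6 |
| north-west | 96.0 | 54.4 | 43.4 |

(standard deviation of a reading: 0.5 percentage points)

- the numbers in the tables scatter by 0.5 percentage points (one standard deviation)
- candidate steps: starting material + reagent + by-product -> target + 2 by-product; starting material + reagent -> target + by-product; starting material + protic impurity -> quenched substrate

1. the best flask by amount of target, in percent of the starting material charged; "all alike" if 1.5 percentage points covers them all (cedar / oak / elm / alder / ash / all alike)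
2. amount of target at the end, in percent of the starting material charged, cedar
3. amount of target at the end, in percent of the starting material charged, oak
4. amount of target at the end, in percent of the starting material charged, elm
5. amount of target at the end, in percent of the starting material charged, alder
6. amount of target at the end, in percent of the starting material charged, ash

The south run had lost 4.20% of its starting material at 3.00 h with target at 0%, so the quench came first. The part missing from target plus starting material read 5.10% in the east run at 48.0 h and 2.20% in the north-west run at 96.0 h, against impurity-to-charge ratios of 5.00% and 2.28%. These readings fitted one molecule of starting material lost per molecule of impurity.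

I carried the yield ceiling, 95.0%, the smaller of starting material minus impurity and reagent, over the charge. On the north-west charges it gave 54.8%, against a reading of 54.4%. In the new recipes, starting material after the quench, 19.95 mM, was less than the reagent, 25.2 mM, which made it the limiting reagent. Cedar and ash had 40.0 h at 25 °C after the cold stage, as long as the 40.0 h after which the south run, on a larger charge of starting material, read 84.9% against its own ceiling of 86.9%, so I expected each flask just under the ceiling.

The forecast gave 94.7% for cedar, the same figure for the other flasks, and all alike: “Every flask therefore finishes near 95%, perhaps slightly less”.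

The flasks gave 94.1% for cedar, 94.5% for oak, 94.5% for elm, 94.8% for alder and 94.1% for ash, a spread of 0.70 percentage points, so the answer was all alike. Starting material still stood at 0.860% in cedar and 0.247% in alder at 50.0 h.

    starting material + reagent + by-product → target + 2 by-product (k = 20.0 M⁻² min⁻¹, Ea = 49.0 kJ mol⁻¹)
    starting material + reagent → target + by-product (k = 2.10 × 10⁻⁴ M⁻¹ min⁻¹, Ea = 89.0 kJ mol⁻¹)
    starting material + protic impurity → quenched substrate (k = 3.40 M⁻¹ min⁻¹, Ea = 41.0 kJ mol⁻¹)
    (constants at 25 °C)

A flask like oak but with 84 mM of starting material had a ceiling of 30.0%, below the 95.0% of the recipe, and here the reagent was the smaller term. That flask gave 30.0% target with reagent at 0%, quenched substrate at 1.25% and starting material at 68.8%.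

The numbers in the tables were computed on assumed constants, and the scatter is random.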